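Ring C is read as an oxa-Diels–Alder adduct. O1, C8a, C4a and C4 form an ortho-quinone methide carried by ring A, and C2–C3 is the vinyl group of a ring B styrene. The oxygens at C5, C7 and C8a, ortho and para to C4a, stabilise positive charge at C4, so a salicylaldehyde acetal ionises under a weak chiral acid. The para oxygen of ring B polarises the styrene. One three-component operation forms C3–C4 and O1–C2, closes ring C and sets C2. Its precursors are an achiral aldehyde, an orthoformate and a styrene. C4 emerges as a methyl ether. DDQ raises it to the ketone and hydrogenolysis frees the phenol.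

Key step: step 2

Numbering: flavonoid numbering is used (O1, C2, C3, C4, C4a, C5 to C8, C8a; ring A is the benzo ring, ring B the 2-aryl group, ring C the pyran ring).

Assumption: of the two equally available enantiomers of the acid in step 2, the one that favours 2S is identified in a first screen and the route is written for it.

Step 1
Reactants: 1 3,4,5-trimethoxyphenol
Product: 3 6-hydroxy-2,3,4-trimethoxybenzaldehyde, via salicyl alcohol 2 (not isolated)
Conditions: MgCl2, Et3N, (CH2O)n, MeCN, reflux; 1 M HCl work-up
Reagents that add atoms: formaldehyde (from paraformaldehyde), C=O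
Why: Casnati–Skattebøl ortho-formylation: the magnesium phenoxide of 1 delivers formaldehyde to the ortho carbon to give 2, a second formaldehyde oxidises 2 by Oppenauer-type hydride transfer, and only one aldehyde can form because the two ortho positions are equivalent and the para position is blocked.

Step 2
Reactants: 3 6-hydroxy-2,3,4-trimethoxybenzaldehyde; 4 4-(benzyloxy)-3-methoxystyrene (2 equiv)
Product: 7 (2S,4S)-2-[4-(benzyloxy)-3-methoxyphenyl]-4,5,6,7-tetramethoxychromane, via dimethyl acetal 5 (not isolated), via ortho-quinone methide 6 (not isolated)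
Conditions: HC(OMe)3 (1.5 equiv), imidodiphosphoric acid built from two homochiral 3,3'-bis(2,4,6-triethylphenyl)-BINOL units (5 mol %, whichever enantiomer leads to the 2S series), 5 Å MS, toluene, −20 °C
Reagents that add atoms: trimethyl orthoformate, COC(OC)OC
Why: The acid first catalyses acetal exchange between 3 and the orthoformate to give 5, then ionises 5 with loss of methanol to the methoxy-substituted ortho-quinone methide 6, which stays in the confined chiral pocket through the hydrogen bond between its ring A oxygen and the imidodiphosphate (its O-protonated form is a 2-hydroxyaryl oxocarbenium ion pair). Compound 6 then adds styrene 4 in an inverse-electron-demand oxa-Diels–Alder reaction that is concerted but strongly asynchronous, with C3–C4 bond formation running ahead of O1–C2 closure. The closest known reaction types are the chiral Brønsted acid-catalysed [4+2] cycloaddition of in situ generated ortho-quinone methides with styrenes and the Lewis acid-catalysed chroman synthesis from salicylaldehydes, trimethyl orthoformate and alkenes. Ring C is closed by the [4+2] cycloaddition itself (heterodiene O1=C8a–C4a=C4, dienophile C2=C3), which in the stepwise limit corresponds to 6-exo-trig capture of the para-benzyloxybenzyl cation by the ring A oxygen. C2 is set as S by the catalyst pocket, which exposes one face of bound 6 and fixes the endo orientation of ring B, and C4 follows as S (2,4-cis) from that endo approach to the E-configured methide, although it is erased in step 3. The step needs regioselectivity (CH2 to C4, O1 to the benzylic carbon), secured by the para-benzyloxy group that makes the terminal carbon of 4 the nucleophilic end and by the electrophilic methide carbon of 6, and it needs ionisation of 5 rather than protonation of 4, secured by the donor oxygens at C5, C7 and C8a that let a weak acid suffice.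

Step 3
Reactants: 7 (2S,4S)-2-[4-(benzyloxy)-3-methoxyphenyl]-4,5,6,7-tetramethoxychromane
Product: 9 (2S)-2-[4-(benzyloxy)-3-methoxyphenyl]-5,6,7-trimethoxychroman-4-one, via hemiketal 8 (not isolated)
Conditions: DDQ (1.05 equiv), CH2Cl2/aq. pH 7 phosphate buffer, 0 °C
Reagents that add atoms: water, O
Why: DDQ oxidation of an electron-rich benzylic ether, the reaction type used to cleave para-methoxybenzyl ethers: hydride is abstracted from C4–H, the only C–H benzylic to the tetra-oxygenated ring A, water adds to the oxocarbenium ion to give 8 and loss of methanol leaves the ketone, while the buffered, base-free medium leaves C2 untouched and both C4 epimers converge.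

Step 4
Reactants: 9 (2S)-2-[4-(benzyloxy)-3-methoxyphenyl]-5,6,7-trimethoxychroman-4-one
Product: 10 agecorynin E [(2S)-2-(4-hydroxy-3-methoxyphenyl)-5,6,7-trimethoxychroman-4-one]
Conditions: H2 (1 atm), Pd/C, EtOAc, rt
Reagents that add atoms: none
Why: Catalytic hydrogenolysis of a primary benzyl aryl ether under neutral conditions should be faster than cleavage of the hindered secondary C2–O1 bond and offers no base for retro-oxa-Michael racemisation at C2.

Compound list
1 | 3,4,5-trimethoxyphenol | COc1cc(O)cc(OC)c1OC | starting material
2 | 2-(hydroxymethyl)-3,4,5-trimethoxyphenol (present as its magnesium salt, not isolated) | OCc1c(O)cc(OC)c(OC)c1OC | intermediate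
3 | 6-hydroxy-2,3,4-trimethoxybenzaldehyde | O=Cc1c(O)cc(OC)c(OC)c1OC | intermediate
4 | 4-(benzyloxy)-3-methoxystyrene | C=Cc1ccc(OCc2ccccc2)c(OC)c1 | starting material
5 | 2-(dimethoxymethyl)-3,4,5-trimethoxyphenol (not isolated) | COC(OC)c1c(O)cc(OC)c(OC)c1OC | intermediate
6 | (6E)-6-(methoxymethylidene)-3,4,5-trimethoxycyclohexa-2,4-dien-1-one (not isolated) | CO/C=C1/C(=O)C=C(OC)C(OC)=C1OC | intermediate
7 | (2S,4S)-2-[4-(benzyloxy)-3-methoxyphenyl]-4,5,6,7-tetramethoxychromane | CO[C@H]1C[C@@H](c2ccc(OCc3ccccc3)c(OC)c2)Oc2cc(OC)c(OC)c(OC)c21 | intermediate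
8 | (2S)-2-[4-(benzyloxy)-3-methoxyphenyl]-4,5,6,7-tetramethoxychroman-4-ol (hemiketal, C4 epimers, not isolated) | COC1(O)C[C@@H](c2ccc(OCc3ccccc3)c(OC)c2)Oc2cc(OC)c(OC)c(OC)c21 | intermediate
9 | (2S)-2-[4-(benzyloxy)-3-methoxyphenyl]-5,6,7-trimethoxychroman-4-one | O=C1C[C@@H](c2ccc(OCc3ccccc3)c(OC)c2)Oc2cc(OC)c(OC)c(OC)c21 | intermediate
10 | agecorynin E, (2S)-2-(4-hydroxy-3-methoxyphenyl)-5,6,7-trimethoxychroman-4-one | COc1cc([C@@H]2CC(=O)c3c(cc(OC)c(OC)c3OC)O2)ccc1O | target

Total step count: 4
Longest linear sequence: 4 steps (1 → 3 → 7 → 9 → 10)

Steps most likely to fail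

1. Step 2 (key step).
- What may go wrong: with so electron-rich a styrene the cycloaddition may slide into a stepwise path through a free para-benzyloxybenzyl cation, and facial selectivity at C2 would then be lost.
- The free C8 position of ring A in another molecule may capture 6 in a Friedel–Crafts sense.
- The acid may start cationic oligomerisation of 4, or it may be alkylated by the orthoformate.
- Fallback: resolution in place of asymmetric catalysis. Setting out from 3 and 4, the same three-component cycloaddition is run with Sc(OTf)3 in CH2Cl2 to give the racemic cis-4-methoxyflavan F1. DDQ under the conditions of step 3 gives the racemic benzyl-protected flavanone F2. Kinetic resolution by asymmetric transfer hydrogenation (Cp*RhCl[(R,R)-TsDPEN], HCO2H/Et3N, EtOAc) reduces the 2R enantiomer to the (2R,4R)-flavan-4-ol F3, which is removed by chromatography. The unreacted 2S ketone is 9, where the route is rejoined.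

2. Step 3.
- What may go wrong: hydride abstraction may not stop at C4. Further attack at the C2–H bond, which is benzylic to the dialkoxy ring B, would lead to dehydrogenation towards the flavone and loss of the stereocentre.
- Fallback: solvolysis followed by alcohol oxidation in place of hydride abstraction. Setting out from 7, PPTS in THF/H2O exchanges the labile C4 methoxy group for hydroxy through the ring A-stabilised C4 cation. This gives the (2S)-flavan-4-ol F4 as a mixture of C4 epimers, and Dess–Martin periodinane in CH2Cl2 oxidises both epimers to 9.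

3. Step 4.
- What may go wrong: hydrogenolytic opening of the benzylic C2–O1 bond (ring C opening) or reduction of the C4 ketone may compete with debenzylation.
- Fallback: a silyl ether in place of the benzyl ether, so that no reductive step is needed. Commercial 2-methoxy-4-vinylphenol is silylated (TBSCl, imidazole, DMF) to 4-(tert-butyldimethylsilyloxy)-3-methoxystyrene F5. Setting out from 3, this styrene is taken through the conditions of step 2 to the (2S,4S)-4-methoxyflavan silyl ether F6 and through those of step 3 to the silyl-protected flavanone F7. Et3N·3HF in THF then removes the silyl group without base to give 10.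

Further compounds
F1 | step 2 | racemic cis-2-[4-(benzyloxy)-3-methoxyphenyl]-4,5,6,7-tetramethoxychromane | COC1CC(c2ccc(OCc3ccccc3)c(OC)c2)Oc2cc(OC)c(OC)c(OC)c21
F2 | step 2 | racemic 2-[4-(benzyloxy)-3-methoxyphenyl]-5,6,7-trimethoxychroman-4-one | O=C1CC(c2ccc(OCc3ccccc3)c(OC)c2)Oc2cc(OC)c(OC)c(OC)c21
F3 | step 2 | (2R,4R)-2-[4-(benzyloxy)-3-methoxyphenyl]-5,6,7-trimethoxychroman-4-ol | O[C@@H]1C[C@H](c2ccc(OCc3ccccc3)c(OC)c2)Oc2cc(OC)c(OC)c(OC)c21
F4 | step 3 | (2S)-2-[4-(benzyloxy)-3-methoxyphenyl]-5,6,7-trimethoxychroman-4-ol (C4 epimers) | OC1C[C@@H](c2ccc(OCc3ccccc3)c(OC)c2)Oc2cc(OC)c(OC)c(OC)c21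
F5 | step 4 | 4-(tert-butyldimethylsilyloxy)-3-methoxystyrene | C=Cc1ccc(O[Si](C)(C)C(C)(C)C)c(OC)c1
F6 | step 4 | (2S,4S)-2-[4-(tert-butyldimethylsilyloxy)-3-methoxyphenyl]-4,5,6,7-tetramethoxychromane | CO[C@H]1C[C@@H](c2ccc(O[Si](C)(C)C(C)(C)C)c(OC)c2)Oc2cc(OC)c(OC)c(OC)c21
F7 | step 4 | (2S)-2-[4-(tert-butyldimethylsilyloxy)-3-methoxyphenyl]-5,6,7-trimethoxychroman-4-one | O=C1C[C@@H](c2ccc(O[Si](C)(C)C(C)(C)C)c(OC)c2)Oc2cc(OC)c(OC)c(OC)c21
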